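Each molecule of target takes one molecule of substrate and one of coupling partner, so I start by counting.

| setting | Monday's | Sunday's | south-east | south-west |
|---|---|---|---|---|
| substrate | 0.20 M (fed, over 3.0 h) | 0.20 M (fed, over 3.0 h) | 0.20 M (fed, over 3.0 h) | 0.20 M (fed, over 3.0 h) |
| coupling partner | 0.59 equiv | 1.4 equiv | 1.05 equiv | 0.530 equiv |
| temperature | −45 °C | −25 °C |  |  |
| remark | run made earlier | run made earlier | at −40 °C until 3.0 h, from then on at −10 °C | at −10 °C throughout |
| time |  |  | 4.0 h | 4.0 h |

- Monday's (time / h: target / %): 0.333: 0.1; 1.00: 0; 2.00: 0; 3.00: 1.7; 4.00: 1.8
- Sunday's (time / min: target / %): 10.0: 0; 30.0: 0.8; 60.0: 7.5; 80.0: 14.2; 120: 25.4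

(each reading ± 1 percentage point)

1. which one finishes higher in amount of target, in percent of the substrate charged ("neither" within 2 percentage points) (south-east / south-west / neither)
2. amount of target at the end, in percent of the substrate charged, south-east
3. amount of target at the end, in percent of the substrate charged, south-west

- what was read earlier has a scatter of 1 percentage point, one standard deviation
- percentages count the whole charge, also what has not yet gone in

Following one molecule of substrate, it becomes target only if it meets a partner. That gives 53.0% for south-west and 100% for south-east. I call this number the ceiling C, the smaller of the two charges in percent of the substrate charged; in south-west the coupling partner is the limiting reagent.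

My second way is a clock. Between 80.0 min and 120 min Sunday's target rose by 11 percentage points, a read pace of 0.168 h⁻¹ as a fraction of the charge. At that pace south-west needs 3.15 h to reach C, less than its 4.0 h. South-west has less partner than Sunday's run but stands at −10 °C against −25 °C. For south-west count and clock agree, so I trust a finish just under C.

For south-east they part. Monday's run read 1.7% at the end of a feed at −45 °C, so I expect little from the cold feed at −40 °C, which leaves 1.00 h of warmth. Reaching C in that time takes 5.95 times Sunday's pace, held while both reactants thin. The count has no time in it, so here it cheats: I commit to south-east finishing higher, but well under its C.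

The forecast says south-east, with 80% (64% to 90%) for south-east and 52% (46% to 53%) for south-west, where “the partner limits it”.

South-east ends at 70.4% and south-west at 48.4%, so south-east finishes higher.

    substrate + coupling partner → intermediate (k = 9.08 × 10⁻⁴ M⁻¹ s⁻¹, Ea = 43.0 kJ mol⁻¹)
    intermediate → target (k = 1.66 × 10⁻⁴ s⁻¹, Ea = 70.0 kJ mol⁻¹)
    substrate ⇌ dormant form (K = 2.48, k = 0.00588 s⁻¹, Ea = 70.0 kJ mol⁻¹, ΔH = 1.00 kJ mol⁻¹)
    target ⇌ isomer of the product (K = 0.540, k = 8.27 × 10⁻⁴ s⁻¹, Ea = 75.0 kJ mol⁻¹, ΔH = −43.0 kJ mol⁻¹)
    (constants at −40 °C)

South-east's target stands 30 points under its C at 4.0 h and is 95.8% at 40.0 h. In south-west at 4.0 h, 48.4% of target, 2.08% of isomer of the product, 0.0775% of intermediate and free partner worth 2.46% of the substrate charged add up to 53.0%, against C of 53.0%. A neighbour of south-west charged with 0.130 equiv of coupling partner has C of 13.0% and ends with 12.4% of target and 0.73% of its partner left.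

Readings and results come from a simulation for substances that don't exist; noise was put on by code.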